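**Retrosynthetic overview**

- Feature: in the 27-membered lactone ring (26 C + 1 O), the four neighbouring methylenes C17–C20 are carried as a linear 1,3-diyne, C17≡C18–C19≡C20, whose central C18–C19 bond is the ring-closing bond.
- Ester bond C1(=O)–O–C26: cut to the C18 alkynoic acid 1 and the C8 alkynol 2, which are joined as the acyclic diyne ester 3.
- C18–C19 (sp–sp): cut in the macrocyclic 1,3-diyne lactone 4, which should form from 3 by intramolecular oxidative alkyne coupling.
- Functional-group level: 4 is the 17,19-diyne form of target 5; full hydrogenation turns the diyne into the C17–C20 methylenes.
- Ring order: a single ring, the 27-membered lactone, closed in step 2 before saturation.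

Key step: step 2

Remark: lactone locants are used for 4 and 5 (C1 = carbonyl carbon, C26 = OCH2); the target has no stereocentre, and acid 1 and alcohol 2 are taken as purchasable.

**Route**

Step 1
Reactants: 1 octadec-17-ynoic acid; 2 oct-7-yn-1-ol
Product: 3 oct-7-yn-1-yl octadec-17-ynoate
Conditions: DCC (1.1 equiv), DMAP (0.1 equiv), CH2Cl2, 0 °C to rt
Reagents that add atoms: none
Why: Steglich esterification, in which carbodiimide activation of the acid with DMAP as acyl-transfer catalyst should acylate the unhindered primary alcohol under neutral conditions that leave both terminal alkynes untouched; no stereocentre is formed.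

Step 2
Reactants: 3 oct-7-yn-1-yl octadec-17-ynoate
Product: 4 hexacosa-17,19-diyn-26-olide (1-oxacycloheptacosa-18,20-diyn-2-one)
Conditions: Cu(OAc)2 (10 equiv), pyridine/Et2O (5:1), 45 °C, syringe-pump addition of 3 over 16 h (final ca. 0.002 M)
Reagents that add atoms: none
Why: This is an Eglinton coupling, the oxidative homocoupling of terminal alkynes by stoichiometric Cu(OAc)2 in pyridine, run within one molecule as is known for high-dilution closure of alpha,omega-diyne esters. Each sp C–H bond of 3 is cuprated with pyridine or acetate as base (acetic acid leaves), and two alkynyl ligands on a dicopper core then couple reductively, each divalent copper ending as monovalent copper, to form the C18–C19 sp–sp bond. The ring closes as a 27-membered macrocycle by end-to-end union of the two chain termini, so the new bond and all four sp carbons lie inside the ring, and a ring of this size takes up the linear four-carbon diyne rod without angle strain. No stereocentre is created. The selectivity needed is ring closure over intermolecular coupling to cyclic dimer and oligomers; it is secured by the flexible 23-atom tether that lets the two ends meet freely and by keeping the stationary concentration of 3 very low through slow addition into excess Cu(OAc)2, while regiochemistry is not in question because two equivalent termini of one molecule are joined. Chemoselectivity rests on the two alkyne C–H bonds being the only acidic, copper-binding sites, so the ester and the saturated chain should stay untouched.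

Step 3
Reactants: 4 hexacosa-17,19-diyn-26-olide
Product: 5 26-hexacosanolide (1-oxacycloheptacosan-2-one)
Conditions: H2 (1 atm), 10% Pd/C, EtOAc, rt
Reagents that add atoms: none
Why: Heterogeneous catalytic hydrogenation, in which four equivalents of H2 should add across the two conjugated triple bonds on the palladium surface to turn C17–C20 into methylenes, while the lactone, which has no allylic, propargylic or benzylic C–O bond, is inert and no stereocentre arises.

**Compound list**

1 | octadec-17-ynoic acid | C#CCCCCCCCCCCCCCCCC(=O)O | starting material
2 | oct-7-yn-1-ol | C#CCCCCCCO | starting material
3 | oct-7-yn-1-yl octadec-17-ynoate | C#CCCCCCCCCCCCCCCCC(=O)OCCCCCCC#C | intermediate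
4 | hexacosa-17,19-diyn-26-olide | O=C1CCCCCCCCCCCCCCCC#CC#CCCCCCCO1 | intermediate
5 | 26-hexacosanolide | O=C1CCCCCCCCCCCCCCCCCCCCCCCCCO1 | target

Total step count: 3
Longest linear sequence: 3 steps

**Steps most likely to fail**

First, step 2 (macrocyclization). Intermolecular coupling may overtake ring closure whenever unreacted 3 builds up, for instance if cupration is slow relative to the addition rate, so that cyclic dimer and open-chain oligomers grow at the expense of 4. The fallback makes the sp–sp bond between two separate molecules, where dilution does not matter, and closes the ring at the ester oxygen instead. It sets out from 2: bromination of the alkyne C–H (NBS, cat. AgNO3, acetone, rt) should give 8-bromooct-7-yn-1-ol F1. Cadiot–Chodkiewicz cross-coupling of F1 with acid 1 (cat. CuCl, NH2OH·HCl, aq. n-BuNH2, MeOH/THF, 0 °C) should give 26-hydroxyhexacosa-17,19-diynoic acid F2. Yamaguchi macrolactonization (2,4,6-trichlorobenzoyl chloride, Et3N, THF, rt, then slow addition to DMAP in toluene at 80 °C) passes through 26-hydroxyhexacosa-17,19-diynoic 2,4,6-trichlorobenzoic anhydride F3, which is not isolated, and comes back to the route at 4.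

Second, step 3 (hydrogenation). Hydrogen uptake may stop short of full saturation because the palladium surface is deactivated by copper or pyridine traces carried over from step 2, or is coated by the sparingly soluble waxy product. This would leave partly reduced ene and diene material that is hard to separate from 5. A chelating wash and silica filtration of 4 are assumed beforehand. The fallback is a metal-free hydrogen transfer that sets out from 4: diazene (diimide) F4, generated in the flask from excess p-toluenesulfonyl hydrazide and NaOAc in DME/H2O at reflux, delivers hydrogen pairwise by concerted syn transfer to each C–C multiple bond. The sequence comes back to the route at 5.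

Third, step 1 (esterification). Rearrangement of the carbodiimide-activated acid to an unreactive N-acylurea may compete with acyl transfer, and urea residues may trail the lipophilic ester during purification. The fallback reverses the roles of the partners, so that the C–O bond is made by SN2 alkylation of a carboxylate instead of acyl substitution. It sets out from 2: MsCl and Et3N in CH2Cl2 at 0 °C should give oct-7-yn-1-yl methanesulfonate F5, which alkylates acid 1 in the presence of Cs2CO3 in DMF at 50 °C and comes back to the route at 3.

Further compounds
F1 | step 2 | 8-bromooct-7-yn-1-ol | OCCCCCCC#CBr
F2 | step 2 | 26-hydroxyhexacosa-17,19-diynoic acid | OC(=O)CCCCCCCCCCCCCCCC#CC#CCCCCCCO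
F3 | step 2 | 26-hydroxyhexacosa-17,19-diynoic 2,4,6-trichlorobenzoic anhydride | O=C(OC(=O)CCCCCCCCCCCCCCCC#CC#CCCCCCCO)c1c(Cl)cc(Cl)cc1Cl
F4 | step 3 | diazene (diimide) | N=N
F5 | step 1 | oct-7-yn-1-yl methanesulfonate | C#CCCCCCCOS(C)(=O)=O
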